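Early on the winter flask moves fast: L stands at 35 % after 2.50 h, and the mean of the readings from 8.00 h on is 41.0 %.

| flask | E | G | D | temperature | remark | time |
|---|---|---|---|---|---|---|
| winter | 0.94 M | 0.564 M | 2.7 mM | 25 °C | the very flask that is asked about, followed so far |  |
| noon | 1.9 M | 0.564 M | 2.7 mM | 31 °C | run made earlier |  |
| flask | 0.94 M | 0.564 M | 2.7 mM | 25 °C |  | 25 h |

| run | time / h | L / % | E / % |
|---|---|---|---|
| winter | 2.50 | 35 | 65 |
| winter | 5.00 | 39 | 63 |
| winter | 8.00 | 43 | 63 |
| winter | 10.0 | 40 | 61 |
| winter | 12.0 | 41 | 57 |
| winter | 15.0 | 40 | 60 |
| noon | 0.333 | 17 | 80 |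
| noon | 1.00 | 24 | 76 |
| noon | 1.50 | 25 | 77 |
| noon | 2.50 | 23 | 76 |
| noon | 4.00 | 24 | 75 |
| noon | 5.00 | 25 | 74 |

(each reading ± 1.5 percentage points)

- blue: change nothing and wait 25 h more
- green: at 25 h add D, 50.0 % of the amount charged, then wait 25 h
- ochre: at 25 h add G, 50.0 % of the amount charged, then wait 25 h
- teal: at 25 h raise the temperature by 10 K, then wait 25 h
- violet: at 25 h take out 90 % of the L then present, then wait 25 h

- removed L is counted in
- steps that have been proposed: E + G + D <-> L + D; 2 D -> Z
- additions bring no volume worth counting

- L, in percent of the E first charged, at 25 h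
- the remedy with the largest gain of L, or "none" below 2 percentage points (blue / green / ochre / teal / violet / none)
- L present, with what was taken out counted in, in percent of the E first charged, after blue
- L present, with what was taken out counted in, in percent of the E first charged, after violet

*Why has the winter flask stopped?* Not for want of G: at that flat 0.179 M of G is free, of 0.564 M charged. So either the reaction has reached its balance, or D has gone to Z.

*What number tells these apart?* Divide L by E times free G, all in mol per litre. Winter reads 3.89 /M. That reading is the stall quotient, the reaction quotient taken at the flat. A flat that is a balance keeps this quotient when the charges change, at fixed temperature.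

*And noon?* Noon has more E and runs at 31 °C instead of 25 °C. Its mean L from 1.00 h on is 24.2 %, less than winter's, with free G of 0.104 M. Its quotient reads 3.06 /M. That G is less than winter's, so a reading's scatter weighs more at noon. Winter over noon, the shares stand in a ratio of 1.69 and the quotients in a ratio of 1.27, read at two temperatures.

*But could D be dying all the same?* Yes, a flat cannot show it. The catalyst is tested when the balance is displaced.

*Your reckoning, then?* By my reckoning, L stays near 41.0 % at 25 h and after blue. Holding the quotient at 3.89 /M, ochre reaches 55.7 % and violet 51.7 %, so ochre gives more. Both figures assume D still turns.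

The forecast says 41 % now, from 38.5 % to 44 %; 41.5 % after blue; ochre as the best remedy, with L at about 55 %; and 51 % after violet, from 42 % to 55 %, “if the catalyst is still alive”.

    E + G + D ⇌ L + D, rate k1*[E]*[G]*[D] forward; the back reaction follows from the equilibrium constant (K = 4.06 /M, k = 7.59 /M²/min, Ea = 51.0 kJ/mol, ΔH = −18.0 kJ/mol)
    2 D → Z (k = 2.24 /M/min, Ea = 46.0 kJ/mol)
    (constants at 25 °C)

The asked flask stands at 41.2 %, and ochre gains most, 10 percentage points, with blue at 41.4 % and violet at 47.8 %. At 25.0 h D holds 5.22 % of the catalyst charged. The asked flask's stall quotient is then 3.97 /M, whereas the violet flask ends at 1.78 /M, less than the winter reading. For the flask with 2.3 M of G, the winter quotient gives L of 85.4 %, and that flask holds 85.8 %.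

Readings and results were generated by integration with constants of no real substance, and the scatter is random.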